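The route rests on cutting the O1–C2 bond of the dihydrobenzofuran. C2 is benzylic to the aryl ring it carries (ring A) and stands para to that ring's C4′ oxygen, so a 2,3-diarylpropanoate without any oxygen at C2 can be oxidised at that carbon. Ag2O turns the free 4-hydroxybenzyl unit into a p-quinone methide; the C7a phenol of the benzo ring (ring B) adds to it, closing the furan ring and setting C2 trans to the C3 ester in one operation. The precursor is an (R)-configured α-benzylated arylacetate from an oxazolidinone alkylation, with both reacting phenols free, the two other phenol oxygens benzylated and the C4 aldehyde masked as a dioxolane.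

Key step: step 16

Remarks on the chemistry:
- Atom numbers are those of the 2,3-dihydrobenzofuran core (O1, C2, C3, C3a, C4–C7, C7a).
- The (R) centre of the open-chain precursor is the (3S) centre of the product; only the CIP ranking changes when C2 gains its oxygen.
- The oxygen that becomes O7 is benzylated from step 1 on, so that one reagent removes every phenol protecting group at the end.
- Ring B is built by Claisen rearrangement and oxidative cleavage, which avoids a cross-coupling at a doubly ortho-substituted aryl halide.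
- Assumption: danshensu is used as the free acid.

Step 1
Reactants: 1 protocatechualdehyde
Product: 2 4-(benzyloxy)-3-hydroxybenzaldehyde
Conditions: BnCl, NaHCO3, NaI (cat.), DMF, 40 °C
Reagents that add atoms: benzyl chloride, ClCc1ccccc1
Why: Regioselective Williamson etherification: only the 4-OH, para to the formyl group and therefore the more acidic phenol, is ionised by NaHCO3, so benzylation should occur at O4.

Step 2
Reactants: 2 4-(benzyloxy)-3-hydroxybenzaldehyde
Product: 3 3-(allyloxy)-4-(benzyloxy)benzaldehyde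
Conditions: allyl bromide, K2CO3, DMF, rt
Reagents that add atoms: allyl bromide, BrCC=C
Why: Williamson ether synthesis on the one remaining phenol.

Step 3
Reactants: 3 3-(allyloxy)-4-(benzyloxy)benzaldehyde
Product: 4 2-allyl-4-(benzyloxy)-3-hydroxybenzaldehyde
Conditions: PhNEt2, 190 °C
Reagents that add atoms: none
Why: Aromatic Claisen rearrangement: C2 is the only free ortho position of the allyl aryl ether (C4 carries the benzyloxy group), so the [3,3]-shift should deliver the allyl group between the phenol and the formyl group.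

Step 4
Reactants: 4 2-allyl-4-(benzyloxy)-3-hydroxybenzaldehyde
Product: 5 2-allyl-4-(benzyloxy)-3-[(triisopropylsilyl)oxy]benzaldehyde
Conditions: TIPSOTf, 2,6-lutidine, CH2Cl2, 0 °C to rt
Reagents that add atoms: triisopropylsilyl trifluoromethanesulfonate, CC(C)[Si](OS(=O)(=O)C(F)(F)F)(C(C)C)C(C)C
Why: Silylation of a doubly ortho-substituted phenol with a silyl triflate; the bulky aryl silyl ether is chosen to survive acid catalysis, enolate chemistry and hydroperoxide later on.

Step 5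
Reactants: 5 2-allyl-4-(benzyloxy)-3-[(triisopropylsilyl)oxy]benzaldehyde
Product: 6 2-{2-allyl-4-(benzyloxy)-3-[(triisopropylsilyl)oxy]phenyl}-1,3-dioxolane
Conditions: HOCH2CH2OH, p-TsOH (cat.), benzene, reflux, Dean–Stark
Reagents that add atoms: ethylene glycol, OCCO
Why: Acid-catalysed acetalisation driven by azeotropic removal of water; the phenol is already silylated, so it cannot add to the allyl group under acid.

Step 6
Reactants: 6 2-{2-allyl-4-(benzyloxy)-3-[(triisopropylsilyl)oxy]phenyl}-1,3-dioxolane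
Product: 9 [3-(benzyloxy)-6-(1,3-dioxolan-2-yl)-2-[(triisopropylsilyl)oxy]phenyl]acetic acid, via ozonide 7 (not isolated), via arylacetaldehyde 8 (not isolated)
Conditions: O3, CH2Cl2, −78 °C (Sudan Red 7B end point); PPh3; then NaClO2, NaH2PO4, 2-methyl-2-butene, t-BuOH/H2O, 0 °C
Reagents that add atoms: ozone, [O-][O+]=O; sodium chlorite, [Na+].[O-]Cl=O
Why: Ozonolysis with reductive work-up followed by Pinnick oxidation: the terminal alkene is far more reactive towards ozone than the aryl rings, the benzyl ether or the acetal, and buffered chlorite with a hypochlorite scavenger should oxidise the crude aldehyde 8 without touching the dioxolane or the silyl ether.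

Step 7
Reactants: 9 [3-(benzyloxy)-6-(1,3-dioxolan-2-yl)-2-[(triisopropylsilyl)oxy]phenyl]acetic acid; 10 (4R)-4-benzyl-1,3-oxazolidin-2-one
Product: 12 (4R)-4-benzyl-3-{[3-(benzyloxy)-6-(1,3-dioxolan-2-yl)-2-[(triisopropylsilyl)oxy]phenyl]acetyl}-1,3-oxazolidin-2-one, via mixed pivalic anhydride 11 (not isolated)
Conditions: PivCl, Et3N, THF, −20 °C; then 10, LiCl, rt
Reagents that add atoms: none
Why: N-Acylation through a mixed pivalic anhydride: the oxazolidinone, activated by LiCl and Et3N, should attack the unhindered arylacetyl carbonyl of 11 and not the pivaloyl one.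

Step 8
Reactants: 1 protocatechualdehyde
Product: 13 3-(benzyloxy)-4-hydroxybenzaldehyde
Conditions: NaH (2.2 equiv), DMSO, rt; BnCl (1.0 equiv); dilute HCl work-up
Reagents that add atoms: benzyl chloride, ClCc1ccccc1
Why: Williamson etherification of the catecholate dianion: the O3 phenoxide is not conjugated with the formyl group and is the more nucleophilic site, so one equivalent of BnCl should alkylate O3 and leave O4 free (the complement of step 1).

Step 9
Reactants: 13 3-(benzyloxy)-4-hydroxybenzaldehyde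
Product: 14 3-(benzyloxy)-4-[(triisopropylsilyl)oxy]benzaldehyde
Conditions: TIPSCl, imidazole, DMF, rt
Reagents that add atoms: chlorotriisopropylsilane, CC(C)[Si](Cl)(C(C)C)C(C)C
Why: Imidazole-promoted silylation of the free phenol, with the same silyl group as on ring B so that both come off together in step 15.

Step 10
Reactants: 14 3-(benzyloxy)-4-[(triisopropylsilyl)oxy]benzaldehyde
Product: 15 {3-(benzyloxy)-4-[(triisopropylsilyl)oxy]phenyl}methanol
Conditions: NaBH4, THF/EtOH, 0 °C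
Reagents that add atoms: none
Why: Hydride reduction of the aryl aldehyde; the bulky aryl silyl ether should tolerate the brief exposure to ethoxide.

Step 11
Reactants: 15 {3-(benzyloxy)-4-[(triisopropylsilyl)oxy]phenyl}methanol
Product: 16 [2-(benzyloxy)-4-(bromomethyl)phenoxy]triisopropylsilane
Conditions: CBr4, PPh3, CH2Cl2, 0 °C; used at once
Reagents that add atoms: tetrabromomethane, BrC(Br)(Br)Br
Why: Appel bromination under neutral conditions, which avoids the HBr that could cleave the silyl ether of this electron-rich benzylic bromide.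

Step 12
Reactants: 12 (4R)-4-benzyl-3-{[3-(benzyloxy)-6-(1,3-dioxolan-2-yl)-2-[(triisopropylsilyl)oxy]phenyl]acetyl}-1,3-oxazolidin-2-one; 16 [2-(benzyloxy)-4-(bromomethyl)phenoxy]triisopropylsilane
Product: 17 (4R)-4-benzyl-3-{(2R)-2-[3-(benzyloxy)-6-(1,3-dioxolan-2-yl)-2-[(triisopropylsilyl)oxy]phenyl]-3-[3-(benzyloxy)-4-[(triisopropylsilyl)oxy]phenyl]propanoyl}-1,3-oxazolidin-2-one
Conditions: NaN(SiMe3)2, THF, −78 °C; then 16, −78 to −40 °C
Reagents that add atoms: none
Why: Evans auxiliary alkylation: the chelated (Z)-sodium enolate should be alkylated by the reactive benzylic bromide on the face away from the C4 benzyl group of the (R)-auxiliary, which sets the new centre (the future C3) as (R).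

Step 13
Reactants: 17 (4R)-4-benzyl-3-{(2R)-2-[3-(benzyloxy)-6-(1,3-dioxolan-2-yl)-2-[(triisopropylsilyl)oxy]phenyl]-3-[3-(benzyloxy)-4-[(triisopropylsilyl)oxy]phenyl]propanoyl}-1,3-oxazolidin-2-one
Product: 19 (2R)-2-[3-(benzyloxy)-6-(1,3-dioxolan-2-yl)-2-[(triisopropylsilyl)oxy]phenyl]-3-[3-(benzyloxy)-4-[(triisopropylsilyl)oxy]phenyl]propanoic acid, via peroxy acid 18 (not isolated)
Conditions: LiOH·H2O, H2O2 (30% aq), THF/H2O, 0 °C; Na2SO3 (aq); dilute HCl to pH 4–5 at 0 °C
Reagents that add atoms: hydrogen peroxide (as LiOOH), OO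
Why: Hydroperoxide cleavage of the imide: the small, weakly basic hydroperoxide anion should attack the hindered exocyclic carbonyl without epimerising the α-aryl centre or cleaving the silyl ethers, and sulfite reduces peroxy acid 18 to the acid.

Step 14
Reactants: 19 (2R)-2-[3-(benzyloxy)-6-(1,3-dioxolan-2-yl)-2-[(triisopropylsilyl)oxy]phenyl]-3-[3-(benzyloxy)-4-[(triisopropylsilyl)oxy]phenyl]propanoic acid
Product: 20 methyl (2R)-2-[3-(benzyloxy)-6-(1,3-dioxolan-2-yl)-2-[(triisopropylsilyl)oxy]phenyl]-3-[3-(benzyloxy)-4-[(triisopropylsilyl)oxy]phenyl]propanoate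
Conditions: Me3SiCHN2, toluene/MeOH, 0 °C
Reagents that add atoms: (trimethylsilyl)diazomethane, C[Si](C)(C)C=[N+]=[N-]
Why: Esterification of the carboxylic acid with a diazoalkane under neutral conditions, which should leave the α-aryl stereocentre, the acetal and the silyl ethers untouched.

Step 15
Reactants: 20 methyl (2R)-2-[3-(benzyloxy)-6-(1,3-dioxolan-2-yl)-2-[(triisopropylsilyl)oxy]phenyl]-3-[3-(benzyloxy)-4-[(triisopropylsilyl)oxy]phenyl]propanoate
Product: 21 methyl (2R)-2-[3-(benzyloxy)-6-(1,3-dioxolan-2-yl)-2-hydroxyphenyl]-3-[3-(benzyloxy)-4-hydroxyphenyl]propanoate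
Conditions: Bu4NF, AcOH, THF, 0 °C; used at once
Reagents that add atoms: none
Why: Fluoride desilylation of both aryl silyl ethers; acetic acid keeps the liberated phenols protonated, so neither lactonisation onto the ester nor epimerisation of the α-aryl ester should occur, and the dioxolane is not affected.

Step 16
Reactants: 21 methyl (2R)-2-[3-(benzyloxy)-6-(1,3-dioxolan-2-yl)-2-hydroxyphenyl]-3-[3-(benzyloxy)-4-hydroxyphenyl]propanoate
Product: 23 methyl (2S,3S)-7-(benzyloxy)-2-[3-(benzyloxy)-4-hydroxyphenyl]-4-(1,3-dioxolan-2-yl)-2,3-dihydro-1-benzofuran-3-carboxylate, via p-quinone methide 22 (not isolated)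
Conditions: Ag2O (1.2 equiv), CH2Cl2, 4 Å molecular sieves, rt, dark
Reagents that add atoms: none
Why: Ag2O takes two electrons and two protons from the ring A 4-hydroxybenzyl unit, the only phenol with a benzylic CH2 para to its oxygen, to give p-quinone methide 22, whose exocyclic carbon is the future C2; the ring B phenol then adds to that carbon in an oxa-1,6-conjugate addition that restores the aromaticity of ring A. The closest known reaction type is the Ag2O or DDQ oxidation of 4-hydroxybenzyl phenols to p-quinone methides that are captured intramolecularly to give trans-2-aryl-2,3-dihydrobenzofurans, the same closure that ends the oxidative dimerisation of ferulate esters. The dihydrofuran ring closes in a 5-exo-trig mode. The new C2 stereocentre is controlled by the C3 stereocentre from step 12: the aryl group should take the face anti to the ester, which is also the thermodynamically preferred trans arrangement, giving (2S,3S). The step needs oxidation of ring A in preference to ring B, and ring closure faster than tautomerisation of 22 to the 2,3-diarylacrylate. The first should be secured by the more electron-rich para-alkyl phenol of ring A (the ring B phenol is hindered, hydrogen-bonded to the ester and flanked by electron-poor substituents), the second by the neutral, base-free heterogeneous oxidant and the nucleophile held five atoms away.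

Step 17
Reactants: 23 methyl (2S,3S)-7-(benzyloxy)-2-[3-(benzyloxy)-4-hydroxyphenyl]-4-(1,3-dioxolan-2-yl)-2,3-dihydro-1-benzofuran-3-carboxylate
Product: 24 methyl (2S,3S)-7-(benzyloxy)-2-[3-(benzyloxy)-4-hydroxyphenyl]-4-formyl-2,3-dihydro-1-benzofuran-3-carboxylate
Conditions: 1 M HCl (aq), THF, 0 °C to rt
Reagents that add atoms: water, O
Why: Acid-catalysed acetal hydrolysis: the electron-rich aryl dioxolane should hydrolyse under mild aqueous acid, and any reversible ionisation of the C2–O1 benzylic ether would return to the favoured trans isomer.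

Step 18
Reactants: 25 danshensu, (2R)-3-(3,4-dihydroxyphenyl)-2-hydroxypropanoic acid
Product: 26 benzyl (2R)-3-[3,4-bis(benzyloxy)phenyl]-2-hydroxypropanoate
Conditions: BnBr (3.3 equiv), K2CO3, DMF, rt, argon
Reagents that add atoms: benzyl bromide, BrCc1ccccc1
Why: Williamson O-alkylation of the two phenoxides and the carboxylate; the secondary alcohol is not ionised by K2CO3 and should stay free.

Step 19
Reactants: 24 methyl (2S,3S)-7-(benzyloxy)-2-[3-(benzyloxy)-4-hydroxyphenyl]-4-formyl-2,3-dihydro-1-benzofuran-3-carboxylate; 26 benzyl (2R)-3-[3,4-bis(benzyloxy)phenyl]-2-hydroxypropanoate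
Product: 28 benzyl (2R)-3-[3,4-bis(benzyloxy)phenyl]-2-({(2E)-3-[(2S,3S)-7-(benzyloxy)-2-[3-(benzyloxy)-4-hydroxyphenyl]-3-(methoxycarbonyl)-2,3-dihydro-1-benzofuran-4-yl]prop-2-enoyl}oxy)propanoate, via phosphorus ylide 27 (not isolated)
Conditions: 26 (1.3 equiv), Ph3P=C=C=O (1.2 equiv), toluene, 90 °C; then 24, 80 °C
Reagents that add atoms: (triphenylphosphoranylidene)ketene, O=C=C=P(c1ccccc1)(c1ccccc1)c1ccccc1
Why: Addition of the secondary alcohol to the cumulated ylide gives the ester-stabilised phosphorane 27, whose Wittig olefination of the aryl aldehyde should give the (E)-acrylate under base-free conditions that leave the free phenol, the C3 stereocentre and the lactate stereocentre alone.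

Step 20
Reactants: 28 benzyl (2R)-3-[3,4-bis(benzyloxy)phenyl]-2-({(2E)-3-[(2S,3S)-7-(benzyloxy)-2-[3-(benzyloxy)-4-hydroxyphenyl]-3-(methoxycarbonyl)-2,3-dihydro-1-benzofuran-4-yl]prop-2-enoyl}oxy)propanoate
Product: 29 monomethyl lithospermate, (2R)-3-(3,4-dihydroxyphenyl)-2-({(2E)-3-[(2S,3S)-2-(3,4-dihydroxyphenyl)-7-hydroxy-3-(methoxycarbonyl)-2,3-dihydro-1-benzofuran-4-yl]prop-2-enoyl}oxy)propanoic acid
Conditions: BCl3, C6HMe5, CH2Cl2, −78 to −30 °C; aqueous quench
Reagents that add atoms: none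
Why: Lewis-acid debenzylation with a cation scavenger: BCl3 should cleave the four aryl benzyl ethers and the benzyl ester at low temperature while pentamethylbenzene traps the benzyl cations by Friedel–Crafts alkylation, leaving the methyl ester, the acrylate and the three stereocentres as they are.

Compound list

1 | protocatechualdehyde (3,4-dihydroxybenzaldehyde) | O=Cc1ccc(O)c(O)c1 | starting material
2 | 4-(benzyloxy)-3-hydroxybenzaldehyde | O=Cc1ccc(OCc2ccccc2)c(O)c1 | intermediate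
3 | 3-(allyloxy)-4-(benzyloxy)benzaldehyde | O=Cc1ccc(OCc2ccccc2)c(OCC=C)c1 | intermediate
4 | 2-allyl-4-(benzyloxy)-3-hydroxybenzaldehyde | O=Cc1ccc(OCc2ccccc2)c(O)c1CC=C | intermediate
5 | 2-allyl-4-(benzyloxy)-3-[(triisopropylsilyl)oxy]benzaldehyde | O=Cc1ccc(OCc2ccccc2)c(O[Si](C(C)C)(C(C)C)C(C)C)c1CC=C | intermediate
6 | 2-{2-allyl-4-(benzyloxy)-3-[(triisopropylsilyl)oxy]phenyl}-1,3-dioxolane | C=CCc1c(C2OCCO2)ccc(OCc2ccccc2)c1O[Si](C(C)C)(C(C)C)C(C)C | intermediate
7 | ozonide of 6, 3-{[3-(benzyloxy)-6-(1,3-dioxolan-2-yl)-2-[(triisopropylsilyl)oxy]phenyl]methyl}-1,2,4-trioxolane (not isolated) | O1OC(Cc2c(C3OCCO3)ccc(OCc3ccccc3)c2O[Si](C(C)C)(C(C)C)C(C)C)OC1 | intermediate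
8 | [3-(benzyloxy)-6-(1,3-dioxolan-2-yl)-2-[(triisopropylsilyl)oxy]phenyl]acetaldehyde (not isolated) | O=CCc1c(C2OCCO2)ccc(OCc2ccccc2)c1O[Si](C(C)C)(C(C)C)C(C)C | intermediate
9 | [3-(benzyloxy)-6-(1,3-dioxolan-2-yl)-2-[(triisopropylsilyl)oxy]phenyl]acetic acid | OC(=O)Cc1c(C2OCCO2)ccc(OCc2ccccc2)c1O[Si](C(C)C)(C(C)C)C(C)C | intermediate
10 | (4R)-4-benzyl-1,3-oxazolidin-2-one | O=C1OC[C@@H](Cc2ccccc2)N1 | starting material
11 | mixed anhydride of 9 with pivalic acid (not isolated) | CC(C)(C)C(=O)OC(=O)Cc1c(C2OCCO2)ccc(OCc2ccccc2)c1O[Si](C(C)C)(C(C)C)C(C)C | intermediate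
12 | (4R)-4-benzyl-3-{[3-(benzyloxy)-6-(1,3-dioxolan-2-yl)-2-[(triisopropylsilyl)oxy]phenyl]acetyl}-1,3-oxazolidin-2-one | O=C1OC[C@@H](Cc2ccccc2)N1C(=O)Cc1c(C2OCCO2)ccc(OCc2ccccc2)c1O[Si](C(C)C)(C(C)C)C(C)C | intermediate
13 | 3-(benzyloxy)-4-hydroxybenzaldehyde | O=Cc1ccc(O)c(OCc2ccccc2)c1 | intermediate
14 | 3-(benzyloxy)-4-[(triisopropylsilyl)oxy]benzaldehyde | O=Cc1ccc(O[Si](C(C)C)(C(C)C)C(C)C)c(OCc2ccccc2)c1 | intermediate
15 | {3-(benzyloxy)-4-[(triisopropylsilyl)oxy]phenyl}methanol | OCc1ccc(O[Si](C(C)C)(C(C)C)C(C)C)c(OCc2ccccc2)c1 | intermediate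
16 | [2-(benzyloxy)-4-(bromomethyl)phenoxy]triisopropylsilane | BrCc1ccc(O[Si](C(C)C)(C(C)C)C(C)C)c(OCc2ccccc2)c1 | intermediate
17 | (4R)-4-benzyl-3-{(2R)-2-[3-(benzyloxy)-6-(1,3-dioxolan-2-yl)-2-[(triisopropylsilyl)oxy]phenyl]-3-[3-(benzyloxy)-4-[(triisopropylsilyl)oxy]phenyl]propanoyl}-1,3-oxazolidin-2-one | O=C1OC[C@@H](Cc2ccccc2)N1C(=O)[C@H](Cc1ccc(O[Si](C(C)C)(C(C)C)C(C)C)c(OCc2ccccc2)c1)c1c(C2OCCO2)ccc(OCc2ccccc2)c1O[Si](C(C)C)(C(C)C)C(C)C | intermediate
18 | (2R)-2-[3-(benzyloxy)-6-(1,3-dioxolan-2-yl)-2-[(triisopropylsilyl)oxy]phenyl]-3-[3-(benzyloxy)-4-[(triisopropylsilyl)oxy]phenyl]propaneperoxoic acid (not isolated) | OOC(=O)[C@H](Cc1ccc(O[Si](C(C)C)(C(C)C)C(C)C)c(OCc2ccccc2)c1)c1c(C2OCCO2)ccc(OCc2ccccc2)c1O[Si](C(C)C)(C(C)C)C(C)C | intermediate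
19 | (2R)-2-[3-(benzyloxy)-6-(1,3-dioxolan-2-yl)-2-[(triisopropylsilyl)oxy]phenyl]-3-[3-(benzyloxy)-4-[(triisopropylsilyl)oxy]phenyl]propanoic acid | OC(=O)[C@H](Cc1ccc(O[Si](C(C)C)(C(C)C)C(C)C)c(OCc2ccccc2)c1)c1c(C2OCCO2)ccc(OCc2ccccc2)c1O[Si](C(C)C)(C(C)C)C(C)C | intermediate
20 | methyl (2R)-2-[3-(benzyloxy)-6-(1,3-dioxolan-2-yl)-2-[(triisopropylsilyl)oxy]phenyl]-3-[3-(benzyloxy)-4-[(triisopropylsilyl)oxy]phenyl]propanoate | COC(=O)[C@H](Cc1ccc(O[Si](C(C)C)(C(C)C)C(C)C)c(OCc2ccccc2)c1)c1c(C2OCCO2)ccc(OCc2ccccc2)c1O[Si](C(C)C)(C(C)C)C(C)C | intermediate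
21 | methyl (2R)-2-[3-(benzyloxy)-6-(1,3-dioxolan-2-yl)-2-hydroxyphenyl]-3-[3-(benzyloxy)-4-hydroxyphenyl]propanoate (key-step precursor) | COC(=O)[C@H](Cc1ccc(O)c(OCc2ccccc2)c1)c1c(C2OCCO2)ccc(OCc2ccccc2)c1O | intermediate
22 | methyl (2R)-2-[3-(benzyloxy)-6-(1,3-dioxolan-2-yl)-2-hydroxyphenyl]-3-[3-(benzyloxy)-4-oxocyclohexa-2,5-dien-1-ylidene]propanoate (p-quinone methide, exocyclic alkene geometry not defined, not isolated) | COC(=O)[C@H](C=C1C=CC(=O)C(OCc2ccccc2)=C1)c1c(C2OCCO2)ccc(OCc2ccccc2)c1O | intermediate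
23 | methyl (2S,3S)-7-(benzyloxy)-2-[3-(benzyloxy)-4-hydroxyphenyl]-4-(1,3-dioxolan-2-yl)-2,3-dihydro-1-benzofuran-3-carboxylate (key-step product) | COC(=O)[C@H]1c2c(C3OCCO3)ccc(OCc3ccccc3)c2O[C@@H]1c1ccc(O)c(OCc2ccccc2)c1 | intermediate
24 | methyl (2S,3S)-7-(benzyloxy)-2-[3-(benzyloxy)-4-hydroxyphenyl]-4-formyl-2,3-dihydro-1-benzofuran-3-carboxylate | COC(=O)[C@H]1c2c(C=O)ccc(OCc3ccccc3)c2O[C@@H]1c1ccc(O)c(OCc2ccccc2)c1 | intermediate
25 | danshensu, (2R)-3-(3,4-dihydroxyphenyl)-2-hydroxypropanoic acid | O[C@H](Cc1ccc(O)c(O)c1)C(=O)O | starting material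
26 | benzyl (2R)-3-[3,4-bis(benzyloxy)phenyl]-2-hydroxypropanoate | O[C@H](Cc1ccc(OCc2ccccc2)c(OCc2ccccc2)c1)C(=O)OCc1ccccc1 | intermediate
27 | benzyl (2R)-3-[3,4-bis(benzyloxy)phenyl]-2-{[(triphenyl-λ5-phosphanylidene)acetyl]oxy}propanoate (not isolated) | O=C(C=P(c1ccccc1)(c1ccccc1)c1ccccc1)O[C@H](Cc1ccc(OCc2ccccc2)c(OCc2ccccc2)c1)C(=O)OCc1ccccc1 | intermediate
28 | benzyl (2R)-3-[3,4-bis(benzyloxy)phenyl]-2-({(2E)-3-[(2S,3S)-7-(benzyloxy)-2-[3-(benzyloxy)-4-hydroxyphenyl]-3-(methoxycarbonyl)-2,3-dihydro-1-benzofuran-4-yl]prop-2-enoyl}oxy)propanoate | COC(=O)[C@H]1c2c(/C=C/C(=O)O[C@H](Cc3ccc(OCc4ccccc4)c(OCc4ccccc4)c3)C(=O)OCc3ccccc3)ccc(OCc3ccccc3)c2O[C@@H]1c1ccc(O)c(OCc2ccccc2)c1 | intermediate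
29 | monomethyl lithospermate | COC(=O)[C@H]1c2c(/C=C/C(=O)O[C@H](Cc3ccc(O)c(O)c3)C(=O)O)ccc(O)c2O[C@@H]1c1ccc(O)c(O)c1 | target

Total step count: 20. Longest linear sequence: 15 steps (steps 1–7, 12–17, 19 and 20).

Steps most likely to fail

Step 16 (key step). The oxidation may take a wrong course: one-electron phenoxyl coupling, a second oxidation of the product phenol to the benzofuran, or tautomerisation of the quinone methide to the 2,3-diarylacrylate, which erases the C3 stereocentre. The fallback sets out from acid 9 and aldehyde 14 and comes back to the route at 23. It creates the electrophilic C2 by ionisation of a benzylic alcohol instead of by oxidation.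
- Acid 9 is joined to (4S)-4-benzyl-1,3-oxazolidin-2-one (PivCl, Et3N; LiCl) to give the (S)-auxiliary imide F1. The enantiomeric auxiliary is needed because the boron aldol addition takes the enolate face opposite to the one used in the alkylation.
- The boron enolate of F1 (Bu2BOTf, i-Pr2NEt, CH2Cl2, −78 °C) should add to aldehyde 14 in a syn-aldol addition to give the syn-aldol imide F2.
- LiOH/H2O2 cleavage should give the hydroxy acid F3, and Me3SiCHN2 the hydroxy methyl ester F4.
- Buffered Bu4NF should give the triol F5.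
- PPTS in CH2Cl2 over molecular sieves should ionise the 4-hydroxybenzylic alcohol of F5; capture by the ring B phenol (SN1 etherification, trans by thermodynamic control) would give 23.

Step 12. The enolate carbon is flanked by a 2,6-disubstituted aryl ring, so C-alkylation may become slower than fragmentation of the enolate to an arylketene, or the facial selectivity may erode. The fallback sets out from acid 9 and bromide 16 and comes back at 20. It gives up auxiliary control in favour of a smaller enolate and a resolution.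
- Me3SiCHN2 converts 9 into the methyl arylacetate F6.
- Its lithium enolate (LiN(i-Pr)2, THF/DMPU, −78 °C) is alkylated with 16 to give the racemic methyl ester F7.
- Preparative chromatography on a chiral stationary phase separates the (R)-enantiomer, which is 20.

Step 20. BCl3 may ionise the C2–O1 benzylic ether, leading to ring opening or capture of the cation by the scavenger, or the benzyl ester may be cleaved incompletely. The fallback sets out from 23 and danshensu 25 and comes back at 29. It removes the benzyl ethers by hydrogenolysis before the acrylate exists and carries danshensu with allyl groups.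
- H2 over Pd/C in EtOAc should convert 23 into the triphenol acetal F8.
- 1 M HCl in THF should give the triphenol aldehyde F9.
- Danshensu 25 with allyl bromide and K2CO3 in DMF should give the tri-O-allyl danshensu F10.
- F10 with Ph3P=C=C=O in hot toluene should give the allyl-protected ylide F11, which olefinates F9 to the allyl-protected ester F12.
- Pd(PPh3)4 with morpholine in THF (zerovalent palladium, allyl transfer to the amine) should remove the allyl ester and both allyl ethers under neutral conditions and give 29.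

Further compounds

F1 | step 16 | (4S)-4-benzyl-3-{[3-(benzyloxy)-6-(1,3-dioxolan-2-yl)-2-[(triisopropylsilyl)oxy]phenyl]acetyl}-1,3-oxazolidin-2-one | O=C1OC[C@H](Cc2ccccc2)N1C(=O)Cc1c(C2OCCO2)ccc(OCc2ccccc2)c1O[Si](C(C)C)(C(C)C)C(C)C
F2 | step 16 | (4S)-4-benzyl-3-{(2S,3S)-2-[3-(benzyloxy)-6-(1,3-dioxolan-2-yl)-2-[(triisopropylsilyl)oxy]phenyl]-3-[3-(benzyloxy)-4-[(triisopropylsilyl)oxy]phenyl]-3-hydroxypropanoyl}-1,3-oxazolidin-2-one | O=C1OC[C@H](Cc2ccccc2)N1C(=O)[C@H]([C@H](O)c1ccc(O[Si](C(C)C)(C(C)C)C(C)C)c(OCc2ccccc2)c1)c1c(C2OCCO2)ccc(OCc2ccccc2)c1O[Si](C(C)C)(C(C)C)C(C)C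
F3 | step 16 | (2S,3S)-2-[3-(benzyloxy)-6-(1,3-dioxolan-2-yl)-2-[(triisopropylsilyl)oxy]phenyl]-3-[3-(benzyloxy)-4-[(triisopropylsilyl)oxy]phenyl]-3-hydroxypropanoic acid | OC(=O)[C@H]([C@H](O)c1ccc(O[Si](C(C)C)(C(C)C)C(C)C)c(OCc2ccccc2)c1)c1c(C2OCCO2)ccc(OCc2ccccc2)c1O[Si](C(C)C)(C(C)C)C(C)C
F4 | step 16 | methyl (2S,3S)-2-[3-(benzyloxy)-6-(1,3-dioxolan-2-yl)-2-[(triisopropylsilyl)oxy]phenyl]-3-[3-(benzyloxy)-4-[(triisopropylsilyl)oxy]phenyl]-3-hydroxypropanoate | COC(=O)[C@H]([C@H](O)c1ccc(O[Si](C(C)C)(C(C)C)C(C)C)c(OCc2ccccc2)c1)c1c(C2OCCO2)ccc(OCc2ccccc2)c1O[Si](C(C)C)(C(C)C)C(C)C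
F5 | step 16 | methyl (2S,3S)-2-[3-(benzyloxy)-6-(1,3-dioxolan-2-yl)-2-hydroxyphenyl]-3-[3-(benzyloxy)-4-hydroxyphenyl]-3-hydroxypropanoate | COC(=O)[C@H]([C@H](O)c1ccc(O)c(OCc2ccccc2)c1)c1c(C2OCCO2)ccc(OCc2ccccc2)c1O
F6 | step 12 | methyl [3-(benzyloxy)-6-(1,3-dioxolan-2-yl)-2-[(triisopropylsilyl)oxy]phenyl]acetate | COC(=O)Cc1c(C2OCCO2)ccc(OCc2ccccc2)c1O[Si](C(C)C)(C(C)C)C(C)C
F7 | step 12 | racemic methyl 2-[3-(benzyloxy)-6-(1,3-dioxolan-2-yl)-2-[(triisopropylsilyl)oxy]phenyl]-3-[3-(benzyloxy)-4-[(triisopropylsilyl)oxy]phenyl]propanoate | COC(=O)C(Cc1ccc(O[Si](C(C)C)(C(C)C)C(C)C)c(OCc2ccccc2)c1)c1c(C2OCCO2)ccc(OCc2ccccc2)c1O[Si](C(C)C)(C(C)C)C(C)C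
F8 | step 20 | methyl (2S,3S)-2-(3,4-dihydroxyphenyl)-4-(1,3-dioxolan-2-yl)-7-hydroxy-2,3-dihydro-1-benzofuran-3-carboxylate | COC(=O)[C@H]1c2c(C3OCCO3)ccc(O)c2O[C@@H]1c1ccc(O)c(O)c1
F9 | step 20 | methyl (2S,3S)-2-(3,4-dihydroxyphenyl)-4-formyl-7-hydroxy-2,3-dihydro-1-benzofuran-3-carboxylate | COC(=O)[C@H]1c2c(C=O)ccc(O)c2O[C@@H]1c1ccc(O)c(O)c1
F10 | step 20 | allyl (2R)-3-[3,4-bis(allyloxy)phenyl]-2-hydroxypropanoate | O[C@H](Cc1ccc(OCC=C)c(OCC=C)c1)C(=O)OCC=C
F11 | step 20 | allyl (2R)-3-[3,4-bis(allyloxy)phenyl]-2-{[(triphenyl-λ5-phosphanylidene)acetyl]oxy}propanoate | O=C(C=P(c1ccccc1)(c1ccccc1)c1ccccc1)O[C@H](Cc1ccc(OCC=C)c(OCC=C)c1)C(=O)OCC=C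
F12 | step 20 | allyl (2R)-3-[3,4-bis(allyloxy)phenyl]-2-({(2E)-3-[(2S,3S)-2-(3,4-dihydroxyphenyl)-7-hydroxy-3-(methoxycarbonyl)-2,3-dihydro-1-benzofuran-4-yl]prop-2-enoyl}oxy)propanoate | COC(=O)[C@H]1c2c(/C=C/C(=O)O[C@H](Cc3ccc(OCC=C)c(OCC=C)c3)C(=O)OCC=C)ccc(O)c2O[C@@H]1c1ccc(O)c(O)c1
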